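**Plan**

- Retrosynthesis: the top–middle bond C4–C8 is cut first (flavan-4-yl cation arylation). In the middle unit, O1–C2 (Mitsunobu) and C2–ring B (Grignard) are cut next, which leaves a lactol. The lactol is cut at O1–C2 and C3–C4 (amine-catalysed quinone methide annulation), and the resulting benzhydrol at its aryl–C4 bond (aryllithium plus 6-formylcatechin).
- Enabling feature: ring C of the middle unit has O3 and the C4 aryl group trans on C3/C4, and C4 already carries C6 of ring A of the bottom unit. That is the pattern left when an α-oxy enamine adds to the exocyclic carbon of an ortho-quinone methide.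
- Forward: the bottom catechin is benzylated, capped with bromine at C8 and formylated at C6. A lithiated phloroglucinol ring (later ring A of the middle unit) adds to give the benzhydrol. The annulation closes ring C as a lactol, ring B enters by Grignard addition and ring C is closed again. The top unit is attached last at C8 of the middle ring A, and hydrogenolysis frees all phenols.
- Stereochemistry: bottom and top units come from (+)-catechin and (−)-epicatechin. C3 and C4 of the middle unit come from the prolinol catalyst, its C2 from Felkin–Anh addition followed by Mitsunobu inversion, and C4 of the top unit from attack trans to its 3-OH.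

Key step: step 7

Remark on the chemistry: the enamine of the silyloxyacetaldehyde is taken to react as its E isomer in the s-trans arrangement, as α-alkyl enamines of this catalyst do; this assigns the (S)-catalyst, and the mirror-image amine would be needed if the enamine reacted through its Z isomer.
Remark on the chemistry: 3,5-bis(benzyloxy)phenol, the dibenzyl ether of phloroglucinol, is taken as a purchased compound.

**Route**

Step 1
Reactants: 1 (+)-catechin
Product: 2 5,7,3',4'-tetra-O-benzyl-(+)-catechin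
Conditions: BnBr, K2CO3, DMF, 0 °C to rt
Reagents that add atoms: benzyl bromide, BrCc1ccccc1
Why: Williamson etherification with carbonate alkylates only the four phenols and leaves the secondary 3-OH and both stereocentres untouched.

Step 2
Reactants: 2 5,7,3',4'-tetra-O-benzyl-(+)-catechin
Product: 3 8-bromo-5,7,3',4'-tetra-O-benzyl-(+)-catechin
Conditions: N-bromosuccinimide, CH2Cl2, −78 °C to 0 °C
Reagents that add atoms: N-bromosuccinimide, O=C1CCC(=O)N1Br
Why: Electrophilic aromatic bromination goes to C8, the more reactive of the two free carbons of ring A in these benzyl ethers, and the bromine later blocks C8 in steps 4 and 15.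

Step 3
Reactants: 3 8-bromo-5,7,3',4'-tetra-O-benzyl-(+)-catechin
Product: 4 8-bromo-3,5,7,3',4'-penta-O-benzyl-(+)-catechin
Conditions: NaH, BnBr, DMF, 0 °C to rt
Reagents that add atoms: benzyl bromide, BrCc1ccccc1
Why: Williamson etherification of the sodium alkoxide protects O3 against the Vilsmeier reagent and the organolithium of the next steps; the aryl bromide is inert.

Step 4
Reactants: 4 8-bromo-3,5,7,3',4'-penta-O-benzyl-(+)-catechin
Product: 6 8-bromo-6-formyl-3,5,7,3',4'-penta-O-benzyl-(+)-catechin, via aryl iminium chloride 5 (not isolated)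
Conditions: POCl3, DMF, 0 °C to 70 °C; then aq NaOAc
Reagents that add atoms: N,N-dimethylformamide, CN(C)C=O (formyl carbon); water, O (aldehyde oxygen)
Why: Vilsmeier–Haack formylation can only occur at C6, the one free carbon of ring A, which is ortho to two benzyloxy groups and para to O1; hydrolysis of the iminium salt gives the aldehyde.

Step 5
Reactants: 7 3,5-bis(benzyloxy)phenol
Product: 8 3,5-bis(benzyloxy)-2-iodophenol
Conditions: I2, NaHCO3, THF/H2O, 0 °C
Reagents that add atoms: iodine, II
Why: Electrophilic iodination of the phenoxide should go to the carbon ortho to the free oxygen, which is less hindered than the carbon between the two benzyloxy groups.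

Step 6
Reactants: 8 3,5-bis(benzyloxy)-2-iodophenol; 6 8-bromo-6-formyl-3,5,7,3',4'-penta-O-benzyl-(+)-catechin
Product: 10 ortho-hydroxybenzhydrol linking the phloroglucinol ring to C6 of the capped catechin (both carbinol epimers), via lithium 2-lithiophenoxide 9 (not isolated)
Conditions: n-BuLi (2 equiv per 8), THF, −78 °C; then 6, −78 °C; aq NH4Cl at −78 °C; Et3N-washed silica
Reagents that add atoms: none
Why: O-deprotonation and iodine–lithium exchange give the ortho-lithiated phenoxide, whose 1,2-addition to the aldehyde is faster than exchange with the aryl bromide; the carbinol configuration does not matter because step 7 erases it.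

Step 7
Reactants: 10 ortho-hydroxybenzhydrol; 11 (tert-butyldimethylsilyloxy)acetaldehyde
Product: 13 (3R,4R)-3-silyloxy-4-aryl-chroman-2-ol (3,4-trans lactol; both anomers), via ortho-quinone methide 12 (not isolated)
Conditions: (S)-2-[diphenyl(trimethylsilyloxy)methyl]pyrrolidine (20 mol%), AcOH, 11 (3 equiv), CH2Cl2, 0 °C to rt
Reagents that add atoms: none
Why: Acetic acid ionises the doubly activated benzhydrol 10 and loss of water gives ortho-quinone methide 12, while the pyrrolidine condenses with 11 to the α-silyloxy enamine. The enamine carbon adds to the exocyclic carbon of 12 (Michael addition, C3–C4), and the phenoxide then closes on the iminium carbon (O1–C2) by 6-exo-trig attack to give the cyclic N,O-acetal of ring C, which water hydrolyses to lactol 13 with release of the amine. The closest known reaction type is the secondary-amine-catalysed formal [4+2] annulation of enolisable aldehydes with ortho-quinone methides made in situ, which gives trans-3,4-disubstituted chroman-2-ols, together with enamine Michael additions of α-oxygenated acetaldehydes. C3 is set by the catalyst, whose diphenyl(silyloxy)methyl arm shields one face of the s-trans E enamine so that the (S)-amine should lead to 3R; C4 is set by the open, anti-selective Michael transition state, and the 3,4-trans lactol is also the more stable one should C3 equilibrate. The step needs a single quinone methide, C-alkylation at C4 only, and reagent control over the catechin centres: only one phenol is free, ring A of the catechin part is fully substituted (bromine at C8) and cannot compete as a nucleophile, and its stereocentres lie several bonds from C4, so the amine should decide the facial sense.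

Step 8
Reactants: 14 4-bromocatechol
Product: 15 4-bromo-1,2-bis(benzyloxy)benzene
Conditions: BnBr, K2CO3, DMF, rt
Reagents that add atoms: benzyl bromide, BrCc1ccccc1
Why: Williamson etherification of both phenols gives the precursor of the ring B nucleophile.

Step 9
Reactants: 15 4-bromo-1,2-bis(benzyloxy)benzene; 13 3,4-trans lactol
Product: 17 1,2-anti diol (1S,2R,3R), via arylmagnesium bromide 16 (not isolated)
Conditions: 15 (4 equiv), Mg, THF, 50 °C; then 13, THF, −78 °C to −20 °C; aq NH4Cl
Reagents that add atoms: none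
Why: One equivalent of the Grignard reagent opens the lactol to its phenoxide aldehyde and a second adds to the carbonyl; the silyl ether does not chelate, so polar Felkin–Anh addition anti to the silyloxy group should give the 1,2-anti diol (S at the new carbinol carbon).

Step 10
Reactants: 17 1,2-anti diol
Product: 18 3-O-silylated tetra-O-benzyl-epicatechin-(4β→6)-8-bromo-penta-O-benzyl-catechin (middle unit 2,3-cis-3,4-trans)
Conditions: PPh3, diisopropyl azodicarboxylate, THF, 0 °C to rt
Reagents that add atoms: none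
Why: Intramolecular Mitsunobu etherification (6-exo-tet): the phenol, the only acidic OH, displaces the oxyphosphonium of the only free alcohol with inversion, which turns the anti diol into the 2,3-cis ring C with C2 configured R as in epicatechin.

Step 11
Reactants: 18 3-O-silylated dimer
Product: 19 tetra-O-benzyl-epicatechin-(4β→6)-8-bromo-penta-O-benzyl-catechin (free 3-OH on the upper unit)
Conditions: n-Bu4NF, THF, 0 °C to rt
Reagents that add atoms: none
Why: Fluoride cleaves the silyl ether and leaves the benzyl ethers, the aryl bromide and all stereocentres unchanged.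

Step 12
Reactants: 20 (−)-epicatechin
Product: 21 5,7,3',4'-tetra-O-benzyl-(−)-epicatechin
Conditions: BnBr, K2CO3, DMF, 0 °C to rt
Reagents that add atoms: benzyl bromide, BrCc1ccccc1
Why: Williamson etherification of the four phenols, as in step 1.

Step 13
Reactants: 21 5,7,3',4'-tetra-O-benzyl-(−)-epicatechin
Product: 22 8-bromo-5,7,3',4'-tetra-O-benzyl-(−)-epicatechin
Conditions: N-bromosuccinimide, CH2Cl2, −78 °C to 0 °C
Reagents that add atoms: N-bromosuccinimide, O=C1CCC(=O)N1Br
Why: Electrophilic bromination at C8 caps the most nucleophilic carbon of the donor, so that the cation of step 15 cannot attack another donor molecule there.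

Step 14
Reactants: 22 8-bromo-5,7,3',4'-tetra-O-benzyl-(−)-epicatechin
Product: 23 8-bromo-4β-(2-ethoxyethoxy)-5,7,3',4'-tetra-O-benzyl-(−)-epicatechin
Conditions: 2,3-dichloro-5,6-dicyano-1,4-benzoquinone (DDQ), 2-ethoxyethanol, CH2Cl2, rt
Reagents that add atoms: 2-ethoxyethanol, CCOCCO
Why: Benzylic oxidation by hydride abstraction at C4 gives a cation stabilised by the ring A oxygens, which the alcohol captures trans to the 3-OH (4β).

Step 15
Reactants: 19 dimer with free C8 on its upper unit; 23 4-alkoxy donor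
Product: 24 8-bromo-tetra-O-benzyl-epicatechin-(4β→8)-tetra-O-benzyl-epicatechin-(4β→6)-8-bromo-penta-O-benzyl-catechin
Conditions: 23 (1.5 equiv), trimethylsilyl trifluoromethanesulfonate (0.2 equiv), CH2Cl2, −78 °C to −40 °C
Reagents that add atoms: none
Why: Friedel–Crafts-type flavan C4 arylation: the silyl triflate ionises the 4-alkoxy group, and the benzylic cation is attacked by C8 of the middle ring A (the most nucleophilic free arene carbon, both capped rings being fully substituted) from the face trans to the 3-OH of the 2,3-cis donor, which sets the new C4 as 4β.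

Step 16
Reactants: 24 protected trimer
Product: 25 arecatannin B1
Conditions: H2 (1 atm), Pd(OH)2/C, THF/MeOH/H2O, rt
Reagents that add atoms: none
Why: Hydrogenolysis over Pd(OH)2/C cleaves the thirteen benzyl ethers and both aryl C–Br bonds without touching the flavan stereocentres or the interflavan bonds.

**Compound list**

1 | (+)-catechin, (2R,3S) | Oc1cc(O)c2c(c1)O[C@H](c1ccc(O)c(O)c1)[C@@H](O)C2 | starting material
2 | 5,7,3',4'-tetra-O-benzyl-(+)-catechin | c1ccccc1COc1cc(OCc3ccccc3)c2c(c1)O[C@H](c1ccc(OCc3ccccc3)c(OCc3ccccc3)c1)[C@@H](O)C2 | intermediate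
3 | 8-bromo-5,7,3',4'-tetra-O-benzyl-(+)-catechin | c1ccccc1COc1cc(OCc3ccccc3)c2c(c1Br)O[C@H](c1ccc(OCc3ccccc3)c(OCc3ccccc3)c1)[C@@H](O)C2 | intermediate
4 | 8-bromo-3,5,7,3',4'-penta-O-benzyl-(+)-catechin | c1ccccc1COc1cc(OCc3ccccc3)c2c(c1Br)O[C@H](c1ccc(OCc3ccccc3)c(OCc3ccccc3)c1)[C@@H](OCc3ccccc3)C2 | intermediate
5 | C6 dimethyliminium chloride of 4 (not isolated) | c1ccccc1COc1c(C=[N+](C)C)c(OCc3ccccc3)c2c(c1Br)O[C@H](c1ccc(OCc3ccccc3)c(OCc3ccccc3)c1)[C@@H](OCc3ccccc3)C2.[Cl-] | intermediate
6 | 8-bromo-6-formyl-3,5,7,3',4'-penta-O-benzyl-(+)-catechin | c1ccccc1COc1c(C=O)c(OCc3ccccc3)c2c(c1Br)O[C@H](c1ccc(OCc3ccccc3)c(OCc3ccccc3)c1)[C@@H](OCc3ccccc3)C2 | intermediate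
7 | 3,5-bis(benzyloxy)phenol | Oc1cc(OCc2ccccc2)cc(OCc2ccccc2)c1 | starting material
8 | 3,5-bis(benzyloxy)-2-iodophenol | Oc1cc(OCc2ccccc2)cc(OCc2ccccc2)c1I | intermediate
9 | lithium 3,5-bis(benzyloxy)-2-lithiophenoxide (not isolated) | [Li]Oc1cc(OCc2ccccc2)cc(OCc2ccccc2)c1[Li] | intermediate
10 | [2,4-bis(benzyloxy)-6-hydroxyphenyl][(2R,3S)-3,5,7-tris(benzyloxy)-2-[3,4-bis(benzyloxy)phenyl]-8-bromochroman-6-yl]methanol, both carbinol epimers | Oc1cc(OCc3ccccc3)cc(OCc3ccccc3)c1C(O)c1c(OCc3ccccc3)c(Br)c2c(c1OCc3ccccc3)C[C@H](OCc3ccccc3)[C@@H](c1ccc(OCc3ccccc3)c(OCc3ccccc3)c1)O2 | intermediate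
11 | (tert-butyldimethylsilyloxy)acetaldehyde | O=CCO[Si](C)(C)C(C)(C)C | starting material
12 | ortho-quinone methide from 10: 3,5-bis(benzyloxy)-6-(arylmethylidene)cyclohexa-2,4-dien-1-one, aryl = capped catechin-6-yl, alkene geometry open (not isolated) | O=C1C=C(OCc3ccccc3)C=C(OCc3ccccc3)C1=Cc1c(OCc3ccccc3)c(Br)c2c(c1OCc3ccccc3)C[C@H](OCc3ccccc3)[C@@H](c1ccc(OCc3ccccc3)c(OCc3ccccc3)c1)O2 | intermediate
13 | (3R,4R)-5,7-bis(benzyloxy)-3-(tert-butyldimethylsilyloxy)-4-[8-bromo-penta-O-benzyl-catechin-6-yl]chroman-2-ol, 3,4-trans, both anomers | c1c(OCc3ccccc3)cc(OCc3ccccc3)c2c1OC(O)[C@H](O[Si](C)(C)C(C)(C)C)[C@H]2c1c(OCc3ccccc3)c(Br)c2c(c1OCc3ccccc3)C[C@H](OCc3ccccc3)[C@@H](c1ccc(OCc3ccccc3)c(OCc3ccccc3)c1)O2 | intermediate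
14 | 4-bromocatechol | Oc1ccc(Br)cc1O | starting material
15 | 4-bromo-1,2-bis(benzyloxy)benzene | Brc1ccc(OCc2ccccc2)c(OCc2ccccc2)c1 | intermediate
16 | 3,4-bis(benzyloxy)phenylmagnesium bromide (not isolated) | Br[Mg]c1ccc(OCc2ccccc2)c(OCc2ccccc2)c1 | intermediate
17 | (1S,2R,3R)-1-[3,4-bis(benzyloxy)phenyl]-3-[2,4-bis(benzyloxy)-6-hydroxyphenyl]-3-[8-bromo-penta-O-benzyl-catechin-6-yl]-2-(tert-butyldimethylsilyloxy)propan-1-ol, 1,2-anti | Oc1cc(OCc3ccccc3)cc(OCc3ccccc3)c1[C@@H]([C@@H](O[Si](C)(C)C(C)(C)C)[C@@H](O)c1ccc(OCc3ccccc3)c(OCc3ccccc3)c1)c1c(OCc3ccccc3)c(Br)c2c(c1OCc3ccccc3)C[C@H](OCc3ccccc3)[C@@H](c1ccc(OCc3ccccc3)c(OCc3ccccc3)c1)O2 | intermediate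
18 | 3-O-(tert-butyldimethylsilyl)-5,7,3',4'-tetra-O-benzyl-epicatechin-(4β→6)-8-bromo-3,5,7,3',4'-penta-O-benzyl-catechin | c1c(OCc3ccccc3)cc(OCc3ccccc3)c2c1O[C@H](c1ccc(OCc3ccccc3)c(OCc3ccccc3)c1)[C@H](O[Si](C)(C)C(C)(C)C)[C@H]2c1c(OCc3ccccc3)c(Br)c2c(c1OCc3ccccc3)C[C@H](OCc3ccccc3)[C@@H](c1ccc(OCc3ccccc3)c(OCc3ccccc3)c1)O2 | intermediate
19 | 5,7,3',4'-tetra-O-benzyl-epicatechin-(4β→6)-8-bromo-3,5,7,3',4'-penta-O-benzyl-catechin | c1c(OCc3ccccc3)cc(OCc3ccccc3)c2c1O[C@H](c1ccc(OCc3ccccc3)c(OCc3ccccc3)c1)[C@H](O)[C@H]2c1c(OCc3ccccc3)c(Br)c2c(c1OCc3ccccc3)C[C@H](OCc3ccccc3)[C@@H](c1ccc(OCc3ccccc3)c(OCc3ccccc3)c1)O2 | intermediate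
20 | (−)-epicatechin, (2R,3R) | Oc1cc(O)c2c(c1)O[C@H](c1ccc(O)c(O)c1)[C@H](O)C2 | starting material
21 | 5,7,3',4'-tetra-O-benzyl-(−)-epicatechin | c1ccccc1COc1cc(OCc3ccccc3)c2c(c1)O[C@H](c1ccc(OCc3ccccc3)c(OCc3ccccc3)c1)[C@H](O)C2 | intermediate
22 | 8-bromo-5,7,3',4'-tetra-O-benzyl-(−)-epicatechin | c1ccccc1COc1cc(OCc3ccccc3)c2c(c1Br)O[C@H](c1ccc(OCc3ccccc3)c(OCc3ccccc3)c1)[C@H](O)C2 | intermediate
23 | 8-bromo-4β-(2-ethoxyethoxy)-5,7,3',4'-tetra-O-benzyl-(−)-epicatechin | c1ccccc1COc1cc(OCc3ccccc3)c2c(c1Br)O[C@H](c1ccc(OCc3ccccc3)c(OCc3ccccc3)c1)[C@H](O)[C@H]2OCCOCC | intermediate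
24 | 8-bromo-tetra-O-benzyl-epicatechin-(4β→8)-tetra-O-benzyl-epicatechin-(4β→6)-8-bromo-penta-O-benzyl-catechin | c1ccccc1COc1cc(OCc3ccccc3)c2c(c1Br)O[C@H](c1ccc(OCc3ccccc3)c(OCc3ccccc3)c1)[C@H](O)[C@H]2c1c(OCc3ccccc3)cc(OCc3ccccc3)c2c1O[C@H](c1ccc(OCc3ccccc3)c(OCc3ccccc3)c1)[C@H](O)[C@H]2c1c(OCc3ccccc3)c(Br)c2c(c1OCc3ccccc3)C[C@H](OCc3ccccc3)[C@@H](c1ccc(OCc3ccccc3)c(OCc3ccccc3)c1)O2 | intermediate
25 | arecatannin B1, epicatechin-(4β→8)-epicatechin-(4β→6)-catechin | Oc1cc(O)c2c(c1)O[C@H](c1ccc(O)c(O)c1)[C@H](O)[C@H]2c1c(O)cc(O)c2c1O[C@H](c1ccc(O)c(O)c1)[C@H](O)[C@H]2c1c(O)cc2c(c1O)C[C@H](O)[C@@H](c1ccc(O)c(O)c1)O2 | target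

**Step count and risks**

Total step count: 16. Longest linear sequence: 11 steps (1, 2, 3, 4, 6, 7, 9, 10, 11, 15, 16) from (+)-catechin.

Steps most likely to fail:

Step 7. C–C bond formation at the strongly stabilised, tetra-ortho-substituted quinone methide may be slow, so that self-aldol of 11 or capture of the cation by the amine takes over. The facial sense may also be eroded by E/Z isomerism of the silyloxy enamine or by retro-Michael equilibration. The fallback gives up the annulation and makes the C4–C6 bond by flavan-4-yl cation arylation. It sets out from 21, which is oxidised with DDQ and 2-ethoxyethanol to 4β-(2-ethoxyethoxy)-5,7,3',4'-tetra-O-benzyl-(−)-epicatechin F1. F1 is ionised with catalytic trimethylsilyl trifluoromethanesulfonate at −78 °C in the presence of an excess of 4, whose only free ring A carbon is C6 because bromine blocks C8. Attack trans to the 3-OH should give the 4β→6 dimer, and the route is rejoined at 19.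

Step 9. Facial discrimination in the aryl addition may be poor, because delivery by the magnesium phenoxide competes with Felkin–Anh control and enolisation may epimerise C3. The fallback sets out from 13 and avoids both the carbinol and the inversion. The lactol is oxidised with Dess–Martin periodinane to the 3,4-trans 3-silyloxy-dihydrocoumarin F2. One equivalent of the aryllithium made from 15 with n-BuLi at −78 °C is added to give the 2-aryl-chroman-2-ol (cyclic hemiketal) F3. Ionic hydrogenation with Et3SiH and trifluoroacetic acid at −40 °C then reduces the 2-aryl oxocarbenium ion. Hydride should enter anti to the pseudoaxial 3-silyloxy group, which gives the 2,3-cis ring, and the route is rejoined at 18.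

Step 10. The oxyphosphonium at the electron-rich benzylic carbon may ionise before the phenol attacks, which would cost the inversion (2,3-trans ring) or lead to elimination. The fallback sets out from 17 and replaces the phosphonium by a neighbouring group. The silyl ether is removed with n-Bu4NF to give the phenol 1,2-diol (triol) F4. Triethyl orthoformate and pyridinium p-toluenesulfonate convert the diol into the 2-ethoxy-1,3-dioxolane (cyclic orthoformate) F5. On warming this ionises to the bridged 1,3-dioxolan-2-ylium ion, which the phenol can only open from the rear at the benzylic carbon, giving the 2,3-cis chroman 3-O-formate F6. K2CO3 in MeOH removes the formate, and the route is rejoined at 19.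

**Further compounds**

F1 | step 7 | 4β-(2-ethoxyethoxy)-5,7,3',4'-tetra-O-benzyl-(−)-epicatechin | c1ccccc1COc1cc(OCc3ccccc3)c2c(c1)O[C@H](c1ccc(OCc3ccccc3)c(OCc3ccccc3)c1)[C@H](O)[C@H]2OCCOCC
F2 | step 9 | (3R,4R)-5,7-bis(benzyloxy)-3-(tert-butyldimethylsilyloxy)-4-[8-bromo-penta-O-benzyl-catechin-6-yl]chroman-2-one | c1c(OCc3ccccc3)cc(OCc3ccccc3)c2c1OC(=O)[C@H](O[Si](C)(C)C(C)(C)C)[C@H]2c1c(OCc3ccccc3)c(Br)c2c(c1OCc3ccccc3)C[C@H](OCc3ccccc3)[C@@H](c1ccc(OCc3ccccc3)c(OCc3ccccc3)c1)O2
F3 | step 9 | 2-[3,4-bis(benzyloxy)phenyl] derivative of lactol 13 (cyclic hemiketal, C2 open) | c1c(OCc3ccccc3)cc(OCc3ccccc3)c2c1OC(O)(c1ccc(OCc3ccccc3)c(OCc3ccccc3)c1)[C@H](O[Si](C)(C)C(C)(C)C)[C@H]2c1c(OCc3ccccc3)c(Br)c2c(c1OCc3ccccc3)C[C@H](OCc3ccccc3)[C@@H](c1ccc(OCc3ccccc3)c(OCc3ccccc3)c1)O2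
F4 | step 10 | desilylated 17 (phenol with 1,2-anti diol) | Oc1cc(OCc3ccccc3)cc(OCc3ccccc3)c1[C@@H]([C@@H](O)[C@@H](O)c1ccc(OCc3ccccc3)c(OCc3ccccc3)c1)c1c(OCc3ccccc3)c(Br)c2c(c1OCc3ccccc3)C[C@H](OCc3ccccc3)[C@@H](c1ccc(OCc3ccccc3)c(OCc3ccccc3)c1)O2
F5 | step 10 | 2-ethoxy-1,3-dioxolane (cyclic orthoformate) of F4 | Oc1cc(OCc3ccccc3)cc(OCc3ccccc3)c1[C@@H]([C@H]4OC(OCC)O[C@H]4c1ccc(OCc3ccccc3)c(OCc3ccccc3)c1)c1c(OCc3ccccc3)c(Br)c2c(c1OCc3ccccc3)C[C@H](OCc3ccccc3)[C@@H](c1ccc(OCc3ccccc3)c(OCc3ccccc3)c1)O2
F6 | step 10 | 3-O-formate of 19 | c1c(OCc3ccccc3)cc(OCc3ccccc3)c2c1O[C@H](c1ccc(OCc3ccccc3)c(OCc3ccccc3)c1)[C@H](OC=O)[C@H]2c1c(OCc3ccccc3)c(Br)c2c(c1OCc3ccccc3)C[C@H](OCc3ccccc3)[C@@H](c1ccc(OCc3ccccc3)c(OCc3ccccc3)c1)O2
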